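A one-step world has a single clock: E turns into Q, and waiting longer gives more Q. The earlier runs show something else.

the same everywhere: G 1 mol%
- Sunday's: E 0.65 M; D 0.15 M; run made earlier
- Wednesday's: E 0.94 M; D 0.15 M; run made earlier
- ochre: E 1.5 M; D 0.150 M; time 12 min
- teal: E 1.0 M; D 0.150 M; time 12 min

- Sunday's (time / min: Q / %): 1.33: 32; 2.50: 35; 4.00: 39; 5.00: 40; 6.00: 37; 8.00: 40
- Wednesday's (time / min: Q / %): 1.33: 49; 2.50: 47; 4.00: 48; 5.00: 50; 6.00: 54; 8.00: 52

(readings scatter by 2 percentage points)

- the average divides the monomer in chains by the number of chains begun, living and dead together
- the earlier runs do not show the number of chains; that part of a forecast is a guess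

* which of the two ends with the longer chains by the average number of monomer units in a chain (chains begun, living or dead) ("neither" if they lie within 10 %) (ochre / teal / neither)
* average number of monomer units in a chain (chains begun, living or dead) at the end, ochre
* average number of monomer units in a chain (chains begun, living or dead) at the end, teal

From 4.00 min on, Q stood near 39.0 % in Sunday's run and near 51.0 % in Wednesday's, so a second clock was at work. I reckoned with two rates for a growing chain end: how fast it takes E and how fast it dies. The readings give neither rate by itself, but their ratio can be read from where Q stops. If ends die at a steady pace, the ends made from G work for a total time proportional to the G charged, so the logarithm of E's fall is that charge times the ratio. The usual term for a stop of this kind, with E left over, is dead-end polymerisation.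

The natural logarithm of E charged over E left at the stop, per molar of G charged, reads 76.0 M⁻¹ in Sunday's run and 75.9 M⁻¹ in Wednesday's, from different charges of E and G at the same 0.15 M of D. Their mean is the ratio I carried forward, and I call it the reach, 76.0 M⁻¹. I trusted it for ochre and teal, which hold D at 0.150 M too, because the two readings match.

The reach gave me Q of 68.0 % in ochre and 53.2 % in teal. Guessing one chain per G, I divided by the loading and got lengths of 68.0 for ochre and 53.2 for teal, so ochre was longer.

The forecast named ochre, with 67 and 52, close to my figures but not the same, and held that “this ratio survives any constant efficiency”.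

The flask gave ochre as the longer, with 67.2 for ochre and 53.6 for teal.

    E + X → Q + X, rate k1*[X]*[E] (k = 11.0 M⁻¹ s⁻¹)
    X + D → J (k = 0.948 M⁻¹ s⁻¹)
    2 E → L (k = 5.54 × 10⁻⁵ M⁻¹ s⁻¹)
    E + G → X + Q (k = 0.0402 M⁻¹ s⁻¹)
    2 X → Z (k = 4.44 M⁻¹ s⁻¹)

In ochre, Q read 67.2 % at 6.00 min and 67.2 % at 120 min, while E slid from 31.9 % to 23.4 %, so Q is the reading to watch. Teal's Q ended at 53.6 % against the 53.2 % from the reach. For teal with 0.4 mol% of G, the reach gives Q of 26.2 % and a length of 65.5; that flask gave 26.6 % and 66.5.

The earlier runs and the new flask stem from a simulated flask with made-up constants.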